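**Retrosynthetic overview**
- Ring numbering used throughout: C1 (C=O), C2 (acyl-bearing), C3 (enol OH), C4 (carbinol), C5 (C=O), C6 (gem-diprenyl). The target is cut at the C4–CH2 bond: C4 acts as an electrophile (the 1,4,5-trione, i.e. the normally nucleophilic enol carbon raised to the enolonium oxidation level) and a reverse-prenyl boron nucleophile on a chiral binaphthol delivers the prenyl group. This is the last step and sets the only stereocentre.
- The trione comes from oxidation of C4–H in the gem-diprenyl dearomatised acylphloroglucinol, so oxygen goes on before the carbon substituent; it is dried to its anhydrous form in the same step.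
- That compound comes from dearomative gem-diprenylation of phlorisobutyrophenone, itself from Friedel–Crafts acylation of phloroglucinol.
- The boron reagent comes from prenyl chloride, Mg and triisopropyl borate with allylic transposition.
- No ring is formed: the single six-membered carbocycle is the phloroglucinol ring, carried through and dearomatised in step 2.

The facial sense of the binaphthol-controlled allyl transfer is set by the diol; its two enantiomers are equally available, and the one that gives the (4R)-carbinol is chosen by experiment.

**Route**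

Step 1
Reactants: 1 phloroglucinol; 2 isobutyryl chloride
Product: 3 phlorisobutyrophenone (2-methyl-1-(2,4,6-trihydroxyphenyl)propan-1-one)
Conditions: AlCl3 (4 equiv), PhNO2/CH2Cl2, 0 °C → 50 °C; ice/aq. HCl
Reagents that add atoms: none
Why: Friedel–Crafts C-acylation of the very electron-rich triol stops at the mono-ketone because the chelated acyl group deactivates the ring; no stereocentre.

Step 2
Reactants: 3 phlorisobutyrophenone; 4 prenyl bromide (2.1 equiv)
Product: 5 3,5-dihydroxy-2-(2-methylpropanoyl)-6,6-bis(3-methylbut-2-en-1-yl)cyclohexa-2,4-dien-1-one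
Conditions: NaOMe (3 equiv), MeOH, 0 °C; 4 added slowly, 0 °C → rt; aq. HCl; chromatography (removes the 3,5-diprenyl isomer and triprenyl product)
Reagents that add atoms: none
Why: Dearomative geminal C-alkylation of the phloroglucinolate in a protic medium (C- over O-alkylation with a soft allylic halide), where the second prenyl enters the already substituted carbon to give the stabilised vinylogous-acid anion, as in the gem-dimethylation of acylphloroglucinols to acylfilicinic acids and in lupulone syntheses; no stereocentre.

Step 3
Reactants: 5 gem-diprenyl dienone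
Product: 7 3-hydroxy-2-(2-methylpropanoyl)-6,6-bis(3-methylbut-2-en-1-yl)cyclohex-2-ene-1,4,5-trione (anhydrous trione), via trione hydrate 6 (not isolated)
Conditions: Dess–Martin periodinane (2.5 equiv), pyridine (5 equiv), CH2Cl2, 0 °C → rt; aq. Na2S2O3, then NaH2PO4/H3PO4 (pH 3), EtOAc; crude 6 not purified; PhMe azeotrope (≤30 °C, 3×), then 4 Å MS, PhMe, rt, Ar; filter, concentrate, keep as PhMe stock solution under Ar
Reagents that add atoms: Dess–Martin periodinane CC(=O)OI1(OC(C)=O)(OC(C)=O)OC(=O)c2ccccc12 (oxygen at C4); water O (second hydroxyl of hydrate 6, so part of the C4 oxygen of 7 can derive from it)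
Why: Dess–Martin oxidation of a 1,3-dicarbonyl C–H to the vicinal tricarbonyl, in which the pentavalent iodine reagent oxygenates the only unsubstituted enol carbon C4 twice while the prenyl alkenes stay inert, the aqueous work-up leaves the product as its C4 gem-diol 6, and azeotropic drying over molecular sieves dehydrates this crude hydrate to the anhydrous trione that the boron reagent of step 5 requires; no stereocentre.

Step 4
Reactants: 8 prenyl chloride; 9 triisopropyl borate
Product: 12 diisopropyl (2-methylbut-3-en-2-yl)boronate, via prenylmagnesium chloride 10 (not isolated), via chloromagnesium borate complex 11 (not isolated)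
Conditions: Mg (2 equiv), THF, 0 °C; then 9, Et2O, −78 °C → rt; HCl (1 M in Et2O, 1 equiv), 0 °C; filter, distil
Reagents that add atoms: none
Why: Grignard formation followed by SE2' borylation, in which prenylmagnesium halides deliver boron and silicon electrophiles to the tertiary terminus (allylic transposition), and protonolysis of the ate complex as in the standard preparation of allyldiisopropoxyborane; no stereocentre.

Step 5
Reactants: 7 anhydrous trione; 12 diisopropyl (2-methylbut-3-en-2-yl)boronate (1.5 equiv); 13 3,3'-dibromo-1,1'-bi-2-naphthol (1.5 equiv; diol enantiomer chosen for (4R)-16)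
Product: 16 (4R)-3,4-dihydroxy-2-(2-methylpropanoyl)-4,6,6-tris(3-methylbut-2-en-1-yl)cyclohex-2-ene-1,5-dione, via chiral binaphthol boronate 14 (not isolated), via boron alkoxide of the product 15 (not isolated)
Conditions: 12 + 13, PhMe, rt, then vacuum (removes iPrOH); PhMe solution of 7 added at −78 °C, then −40 °C, 24 h, Ar; MeOH then pH 5 citrate buffer, 0 °C; diol recovered by chromatography
Reagents that add atoms: none
Why: Proposed new method: the central C4 carbonyl of the vicinal trione (the ring carbon that is nucleophilic in the parent enol, here an enolonium equivalent) is the most electrophilic and least hindered carbonyl, so the binaphthol-bound tertiary allylboron transfers its allyl group through a closed six-membered Zimmerman–Traxler transition state in which the CH2 terminus bonds to C4 and the double bond shifts to give the linear prenyl group, while the 3,3'-dibromobinaphthol ligand (which stays on boron even if the adjacent C3 enol OH exchanges onto boron and makes the delivery intramolecular) blocks one face so that attack on the Si face of C4=O (priority O > C5 > C3) gives the (4R)-carbinol; the closest known reactions are the reagent-controlled asymmetric allylboration of ketones with 3,3'-disubstituted binaphthol allylboronates, the diol-catalysed allylboration of ketones with allyldiisopropoxyborane and the hydroxyl-directed allylboration of α-hydroxy ketones.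

**Compound list**

1 | phloroglucinol (benzene-1,3,5-triol) | Oc1cc(O)cc(O)c1 | starting material
2 | isobutyryl chloride (2-methylpropanoyl chloride) | CC(C)C(Cl)=O | starting material
3 | phlorisobutyrophenone, 2-methyl-1-(2,4,6-trihydroxyphenyl)propan-1-one | CC(C)C(=O)c1c(O)cc(O)cc1O | intermediate
4 | prenyl bromide (1-bromo-3-methylbut-2-ene) | CC(C)=CCBr | starting material
5 | 3,5-dihydroxy-2-(2-methylpropanoyl)-6,6-bis(3-methylbut-2-en-1-yl)cyclohexa-2,4-dien-1-one | CC(C)=CCC1(CC=C(C)C)C(=O)C(C(=O)C(C)C)=C(O)C=C1O | intermediate
6 | trione hydrate, 3,4,4-trihydroxy-2-(2-methylpropanoyl)-6,6-bis(3-methylbut-2-en-1-yl)cyclohex-2-ene-1,5-dione (not isolated) | CC(C)=CCC1(CC=C(C)C)C(=O)C(C(=O)C(C)C)=C(O)C(O)(O)C1=O | intermediate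
7 | anhydrous trione, 3-hydroxy-2-(2-methylpropanoyl)-6,6-bis(3-methylbut-2-en-1-yl)cyclohex-2-ene-1,4,5-trione | CC(C)=CCC1(CC=C(C)C)C(=O)C(C(=O)C(C)C)=C(O)C(=O)C1=O | intermediate
8 | prenyl chloride (1-chloro-3-methylbut-2-ene) | CC(C)=CCCl | starting material
9 | triisopropyl borate | CC(C)OB(OC(C)C)OC(C)C | starting material
10 | prenylmagnesium chloride, Me2C=CHCH2MgCl (not isolated) | CC(C)=CC[Mg]Cl | intermediate
11 | chloromagnesium triisopropoxy(2-methylbut-3-en-2-yl)borate (not isolated) | C=CC(C)(C)[B-](OC(C)C)(OC(C)C)OC(C)C.[Mg+]Cl | intermediate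
12 | diisopropyl (2-methylbut-3-en-2-yl)boronate | C=CC(C)(C)B(OC(C)C)OC(C)C | intermediate
13 | 3,3'-dibromo-1,1'-bi-2-naphthol (one enantiomer; the axis is not encoded in the SMILES) | Oc1c(Br)cc2ccccc2c1-c1c(O)c(Br)cc2ccccc12 | starting material
14 | 2,6-dibromo-4-(2-methylbut-3-en-2-yl)dinaphtho[2,1-d:1',2'-f][1,3,2]dioxaborepine (not isolated) | C=CC(C)(C)B1Oc2c(Br)cc3ccccc3c2-c2c(O1)c(Br)cc3ccccc23 | intermediate
15 | C4–O borate ester of 16 with the dibromobinaphthol boron unit (4R; not isolated) | CC(C)=CCC1(CC=C(C)C)C(=O)C(C(=O)C(C)C)=C(O)[C@](OB2Oc3c(Br)cc4ccccc4c3-c3c(O2)c(Br)cc4ccccc34)(CC=C(C)C)C1=O | intermediate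
16 | (4R)-3,4-dihydroxy-2-(2-methylpropanoyl)-4,6,6-tris(3-methylbut-2-en-1-yl)cyclohex-2-ene-1,5-dione | CC(C)=CCC1(CC=C(C)C)C(=O)C(C(=O)C(C)C)=C(O)[C@](O)(CC=C(C)C)C1=O | target

**Step count**
Total steps: 5. Longest linear sequence: 4 (steps 1, 2, 3, 5; step 4 is a one-step side branch for the boron reagent).

**Three steps most likely to fail, with fallbacks**

Step 5 (facial selectivity, and possible 1,3-boron shift in the Lewis-acidic binaphthol boronate that would give the reverse-prenyl adduct). The fallback sets out from anhydrous trione 7 and boronate 12. The achiral boronate 12 is added to 7 without any diol (PhMe, 0 °C) to give the racemic carbinol F4. This strong acid is resolved by crystallisation of its salt with trans-cyclohexane-1,2-diamine of the enantiomeric series that deposits the diamine salt of the (4R)-acid F5, in the way hop α-acids are purified as diamine salts. Cold dilute H3PO4 then liberates the acid and the route is rejoined at 16.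

Step 2 (the second prenyl may prefer the free ring carbon and give mainly the 3,5-diprenyl isomer). The fallback sets out from 3. Teuber oxidation with (KSO3)2NO (KH2PO4, acetone/H2O) gives the hydroxyquinone 3,5-dihydroxy-2-(2-methylpropanoyl)cyclohexa-2,5-diene-1,4-dione F1, which has only one free ring carbon. Tsuji–Trost alkylation with methyl prenyl carbonate and the zerovalent palladium complex Pd(PPh3)4 (dry THF, rt, Ar) passes through the mono-prenyl hydroxyquinone 3,5-dihydroxy-2-(2-methylpropanoyl)-6-(3-methylbut-2-en-1-yl)cyclohexa-2,5-diene-1,4-dione F2 and places the second prenyl on the same carbon. This gives the trione directly under anhydrous conditions, and the route is rejoined at 7; compound 5 and step 3 are bypassed.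

Step 3 (over-oxidation, or attack at the acyl-bearing C2 by the iodine reagent). The fallback sets out from 5. Deprotonation with KN(SiMe3)2 (2.2 equiv, THF, −78 °C) and hydroxylation with 2-(phenylsulfonyl)-3-phenyloxaziridine gives the ene-diol (reductone) 3,4,5-trihydroxy-2-(2-methylpropanoyl)-6,6-bis(3-methylbut-2-en-1-yl)cyclohexa-2,4-dien-1-one F3. This ascorbic-acid-like ene-diol is dehydrogenated with 1,4-benzoquinone in dry CH2Cl2 (rt, Ar), which gives the trione without contact with water, and the route is rejoined at 7.

**Further compounds**
F1 | step 2 | 3,5-dihydroxy-2-(2-methylpropanoyl)cyclohexa-2,5-diene-1,4-dione | CC(C)C(=O)C1=C(O)C(=O)C(O)=CC1=O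
F2 | step 2 | 3,5-dihydroxy-2-(2-methylpropanoyl)-6-(3-methylbut-2-en-1-yl)cyclohexa-2,5-diene-1,4-dione | CC(C)C(=O)C1=C(O)C(=O)C(O)=C(CC=C(C)C)C1=O
F3 | step 3 | 3,4,5-trihydroxy-2-(2-methylpropanoyl)-6,6-bis(3-methylbut-2-en-1-yl)cyclohexa-2,4-dien-1-one | CC(C)=CCC1(CC=C(C)C)C(=O)C(C(=O)C(C)C)=C(O)C(O)=C1O
F4 | step 5 | racemic 3,4-dihydroxy-2-(2-methylpropanoyl)-4,6,6-tris(3-methylbut-2-en-1-yl)cyclohex-2-ene-1,5-dione | CC(C)=CCC1(CC=C(C)C)C(=O)C(C(=O)C(C)C)=C(O)C(O)(CC=C(C)C)C1=O
F5 | step 5 | trans-cyclohexane-1,2-diamine salt of 16 (the diamine, a single enantiomer, is drawn without stereodescriptors) | CC(C)=CCC1(CC=C(C)C)C(=O)C(C(=O)C(C)C)=C(O)[C@](O)(CC=C(C)C)C1=O.NC1CCCCC1N
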